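Everything rests on cutting the bond between the quaternary C2 of the pyran ring and the first side-chain methylene, C1'. C2 lies β to C4, so a 2-methylchromone serves as the masked 2H-chromene: copper-catalysed enantioselective conjugate addition of the complete C16 side chain, as its Grignard reagent, to C2 creates the tetrasubstituted, oxygen-bearing stereocentre and joins both halves, and triflation of the C3–C4 enolate in the same flask locks the C3=C4 double bond in place; reduction then removes the C4 oxygen. The precursors are 2,8-dimethyl-6-silyloxychromone and a homoallylic bromide already carrying the (S)-carbinol (from Sharpless epoxidation of geraniol) and both E-alkenes.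

Key step: step 11

Remark on numbering: chromene atoms are O1, C2, C3, C4, C4a, C5 to C8, C8a; side-chain carbons are primed, C1' being bonded to C2. The target is (2S,8'S).

Assumption: the sense of induction of the copper catalyst on a 2-alkylchromone cannot be read from precedent, so the ligand antipode that delivers the alkyl group to the Si face of C2 is chosen from a model run with 2-methylchromone ahead of step 11 (both antipodes are commercial).

**Route**

Step 1
Reactants: 1 4-methoxy-2-methylphenol
Product: 4 1-(2-hydroxy-5-methoxy-3-methylphenyl)ethan-1-one, via 4-methoxy-2-methylphenyl acetate 2 (not isolated), via difluoroboron chelate of the ketone 3 (not isolated)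
Conditions: Ac2O (1.2 equiv), BF3·OEt2 (3 equiv), 90 °C; then aq. NaOAc, EtOH, reflux
Reagents that add atoms: acetic anhydride, CC(=O)OC(C)=O
Why: O-acetylation followed by a BF3-mediated Fries rearrangement should place the acetyl group at the only free position ortho to the phenol oxygen (the para position is blocked by OMe), the ketone being held as its difluoroboron chelate until hydrolysis.

Step 2
Reactants: 4 1-(2-hydroxy-5-methoxy-3-methylphenyl)ethan-1-one
Product: 7 6-hydroxy-2,8-dimethyl-4H-chromen-4-one, via 1-(2-hydroxy-5-methoxy-3-methylphenyl)butane-1,3-dione 5 (not isolated), via 6-methoxy-2,8-dimethyl-4H-chromen-4-one 6 (not isolated)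
Conditions: NaH (4 equiv), EtOAc, THF, reflux; then 48% aq. HBr, AcOH, reflux
Reagents that add atoms: ethyl acetate, CCOC(C)=O
Why: Claisen condensation of the acetophenone enolate with ethyl acetate should give the 1,3-diketone, which cyclodehydrates in acid to the 2-methylchromone, and the hot HBr/AcOH should cleave the aryl methyl ether in the same operation.

Step 3
Reactants: 7 6-hydroxy-2,8-dimethyl-4H-chromen-4-one
Product: 8 2,8-dimethyl-6-(triisopropylsilyloxy)-4H-chromen-4-one
Conditions: TIPSCl, imidazole, DMF, rt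
Reagents that add atoms: chlorotri(propan-2-yl)silane, CC(C)[Si](Cl)(C(C)C)C(C)C
Why: Standard silylation of the phenol gives an aryl silyl ether that should tolerate the Grignard and formate steps and fall to fluoride at the end.

Step 4
Reactants: 9 geraniol
Product: 10 (2S,3S)-2,3-epoxygeraniol
Conditions: Ti(OiPr)4 (5 mol %), L-(+)-diethyl tartrate (7 mol %), t-BuOOH (2 equiv, isooctane), 4 Å molecular sieves, CH2Cl2, −20 °C
Reagents that add atoms: tert-butyl hydroperoxide, CC(C)(C)OO
Why: Katsuki–Sharpless asymmetric epoxidation of the allylic alcohol, in which L-(+)-diethyl tartrate has the established sense for geraniol that leads to the (2S,3S)-epoxide, sets C3, the later C8' carbinol centre.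

Step 5
Reactants: 10 (2S,3S)-2,3-epoxygeraniol
Product: 11 (2R,3S)-1-chloro-2,3-epoxy-3,7-dimethyloct-6-ene
Conditions: PPh3, CCl4, NaHCO3, reflux
Reagents that add atoms: tetrachloromethane, ClC(Cl)(Cl)Cl
Why: Appel chlorination of the primary alcohol under buffered neutral conditions should leave the acid-sensitive trisubstituted epoxide and both stereocentres untouched (the C2 descriptor changes only because Cl raises the priority of C1).

Step 6
Reactants: 11 (2R,3S)-1-chloro-2,3-epoxy-3,7-dimethyloct-6-ene
Product: 13 (3S)-3,7-dimethyloct-6-en-1-yn-3-ol, via lithium (3S)-1-chloro-3,7-dimethylocta-1,6-dien-3-olate 12 (not isolated)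
Conditions: n-BuLi (3.3 equiv), THF, −78 °C → −30 °C; aq. NH4Cl
Reagents that add atoms: none
Why: Base-induced fragmentation of a 2,3-epoxy chloride: deprotonation at the chloromethyl carbon opens the epoxide by C2–O cleavage, a second equivalent of base dehydrochlorinates the chlorovinyl alkoxide to the alkyne and a third deprotonates it, and since the C3–O bond is never broken the 3S configuration is retained.

Step 7
Reactants: 13 (3S)-3,7-dimethyloct-6-en-1-yn-3-ol
Product: 14 triethyl{[(3S)-3,7-dimethyloct-6-en-1-yn-3-yl]oxy}silane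
Conditions: TESOTf, 2,6-lutidine, CH2Cl2, −78 °C → 0 °C
Reagents that add atoms: triethylsilyl trifluoromethanesulfonate, CC[Si](CC)(CC)OS(=O)(=O)C(F)(F)F
Why: The silyl triflate should silylate the hindered tertiary alcohol without touching the terminal alkyne C–H, masking the only acidic proton before the organometallic steps.

Step 8
Reactants: 15 5-bromo-2-methylpent-2-ene
Product: 16 (2E)-5-bromo-2-methylpent-2-en-1-ol
Conditions: SeO2 (0.3 equiv), t-BuOOH (2 equiv), salicylic acid (cat.), CH2Cl2, rt
Reagents that add atoms: tert-butyl hydroperoxide, CC(C)(C)OO (net oxygen source; the oxygen is passed on by catalytic selenium dioxide, O=[Se]=O)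
Why: Allylic oxidation by SeO2 (ene reaction, then [2,3]-sigmatropic shift) attacks the E-methyl group of a gem-dimethyl alkene selectively, so the E-allylic alcohol is expected, any over-oxidised enal being removed by chromatography.

Step 9
Reactants: 16 (2E)-5-bromo-2-methylpent-2-en-1-ol
Product: 17 (2E)-1,5-dibromo-2-methylpent-2-ene
Conditions: PBr3 (0.4 equiv), Et2O, 0 °C
Reagents that add atoms: phosphorus tribromide, BrP(Br)Br
Why: SN2 bromination of the primary allylic alcohol at 0 °C should proceed without allylic transposition or loss of the E geometry.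

Step 10
Reactants: 14 triethyl{[(3S)-3,7-dimethyloct-6-en-1-yn-3-yl]oxy}silane; 17 (2E)-1,5-dibromo-2-methylpent-2-ene
Product: 19 (3E,6E,8S)-1-bromo-4,8,12-trimethyl-8-(triethylsilyloxy)trideca-3,6,11-triene, via (E)-alkenylzirconocene chloride 18 (not isolated)
Conditions: Cp2Zr(H)Cl (1.1 equiv), THF, rt; then 17 (1.2 equiv), Pd(PPh3)4 (5 mol %), THF, rt
Reagents that add atoms: none
Why: Syn hydrozirconation places zirconium on the terminal alkyne carbon (E-alkenyl metal, trisubstituted alkene untouched), and Negishi-type palladium-catalysed alkenyl–allyl coupling should join it to the less hindered CH2 terminus of the π-allyl unit formed from the allylic bromide, with both E geometries kept and the primary alkyl bromide inert.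

Step 11
Reactants: 19 (3E,6E,8S)-1-bromo-4,8,12-trimethyl-8-(triethylsilyloxy)trideca-3,6,11-triene; 8 2,8-dimethyl-6-(triisopropylsilyloxy)-4H-chromen-4-one
Product: 22 (2S)-2,8-dimethyl-2-[(3E,6E,8S)-4,8,12-trimethyl-8-(triethylsilyloxy)trideca-3,6,11-trien-1-yl]-6-(triisopropylsilyloxy)-2H-chromen-4-yl trifluoromethanesulfonate, via side-chain Grignard reagent 20 (not isolated), via bromomagnesium chromen-4-olate 21 (not isolated)
Conditions: Mg turnings (I2-activated), Et2O, rt; the solution of 20 (1.0 equiv) added over 2 h to 8 (1.3 equiv), CuBr·SMe2 (5 mol %), the appropriate enantiomer of 1-[2-(dicyclohexylphosphino)ferrocenyl]ethyldiphenylphosphine (rev-Josiphos, 6 mol %, see assumption), CH2Cl2/t-BuOMe, −78 °C → −40 °C; then N-(5-chloro-2-pyridyl)bis(trifluoromethanesulfonimide) (1.5 equiv), THF, −78 °C → 0 °C; aq. NH4Cl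
Reagents that add atoms: N-(5-chloro-2-pyridyl)bis(trifluoromethanesulfonimide), O=S(=O)(N(c1ccc(Cl)cn1)S(=O)(=O)C(F)(F)F)C(F)(F)F
Why: Proposed new method: Grignard reagent 20 transmetalates to the diphosphine-bound monovalent copper bromide, the resulting chiral alkylcopper species forms a π-complex with C2=C3 of 8, adds oxidatively at C2 to a trivalent copper enolate and reductively eliminates to make the C2–C1' bond, and the bromomagnesium enolate 21 left behind is O-sulfonylated by the N-aryl triflimide, which locks the C3=C4 double bond. The closest known reaction type is the CuBr·SMe2/ferrocenyl diphosphine-catalysed asymmetric conjugate addition of Grignard reagents to chromones that carry hydrogen at C2, together with copper-catalysed Grignard additions that build quaternary centres on 3-substituted cycloalkenones followed by triflation of the magnesium enolate; new here is the 2-alkylchromone acceptor, which makes C2 a tetrasubstituted O-bearing centre. No ring is closed, the pyranone ring of 8 being carried over as the pyran ring of the product. The C2 stereocentre is set by the catalyst alone: the ligand antipode is chosen so that the alkyl group enters on the Si face of C2 (O1, C3 and the methyl carbon counterclockwise), which gives 2S, and the 8'S centre is too remote to match or mismatch. The step needs 1,4-addition to win over 1,2-addition and over deprotonation of the vinylogously acidic 2-methyl group, which the poorly electrophilic vinylogous-ester carbonyl, the low temperature and the slow addition of 20 (free Grignard reagent kept scarce relative to alkylcopper) should secure, and it needs O- instead of C-sulfonylation of a regiodefined enolate, which the hard triflyl donor and the origin of 21 in the conjugate addition provide.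

Step 12
Reactants: 22 (2S)-2,8-dimethyl-2-[(3E,6E,8S)-4,8,12-trimethyl-8-(triethylsilyloxy)trideca-3,6,11-trien-1-yl]-6-(triisopropylsilyloxy)-2H-chromen-4-yl trifluoromethanesulfonate
Product: 23 (2S)-2,8-dimethyl-2-[(3E,6E,8S)-4,8,12-trimethyl-8-(triethylsilyloxy)trideca-3,6,11-trien-1-yl]-6-(triisopropylsilyloxy)-2H-chromene
Conditions: Pd(OAc)2 (5 mol %), PPh3 (10 mol %), HCO2H (2 equiv), n-Bu3N (3 equiv), DMF, 60 °C
Reagents that add atoms: none
Why: Palladium-catalysed formate reduction of the enol triflate (oxidative addition, formate exchange, decarboxylation to a palladium hydride, reductive elimination) should replace OTf by H and leave the C3=C4 alkene of the 2H-chromene, with C2 not involved.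

Step 13
Reactants: 23 (2S)-2,8-dimethyl-2-[(3E,6E,8S)-4,8,12-trimethyl-8-(triethylsilyloxy)trideca-3,6,11-trien-1-yl]-6-(triisopropylsilyloxy)-2H-chromene
Product: 24 (2S)-2-[(3E,6E,8S)-8-hydroxy-4,8,12-trimethyltrideca-3,6,11-trien-1-yl]-2,8-dimethyl-2H-chromen-6-ol (CNP0155965.1)
Conditions: Bu4NF (3 equiv), THF, 0 °C → rt, argon
Reagents that add atoms: none
Why: Fluoride should cleave both the aryl triisopropylsilyl ether and the tertiary triethylsilyl ether under non-acidic conditions that spare the tertiary allylic alcohol, the skipped diene and the chromene.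

**Compound list**

1 | 4-methoxy-2-methylphenol | COc1ccc(O)c(C)c1 | starting material
2 | 4-methoxy-2-methylphenyl acetate | COc1ccc(OC(C)=O)c(C)c1 | intermediate
3 | difluoroboron chelate of 1-(2-hydroxy-5-methoxy-3-methylphenyl)ethan-1-one | CC1=[O+][B-](F)(F)Oc2c1cc(OC)cc2C | intermediate
4 | 1-(2-hydroxy-5-methoxy-3-methylphenyl)ethan-1-one | CC(=O)c1cc(OC)cc(C)c1O | intermediate
5 | 1-(2-hydroxy-5-methoxy-3-methylphenyl)butane-1,3-dione | CC(=O)CC(=O)c1cc(OC)cc(C)c1O | intermediate
6 | 6-methoxy-2,8-dimethyl-4H-chromen-4-one | Cc1cc(=O)c2cc(OC)cc(C)c2o1 | intermediate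
7 | 6-hydroxy-2,8-dimethyl-4H-chromen-4-one | Cc1cc(=O)c2cc(O)cc(C)c2o1 | intermediate
8 | 2,8-dimethyl-6-(triisopropylsilyloxy)-4H-chromen-4-one | Cc1cc(=O)c2cc(O[Si](C(C)C)(C(C)C)C(C)C)cc(C)c2o1 | intermediate
9 | geraniol [(2E)-3,7-dimethylocta-2,6-dien-1-ol] | CC(C)=CCC/C(C)=C/CO | starting material
10 | (2S,3S)-2,3-epoxygeraniol {[(2S,3S)-3-methyl-3-(4-methylpent-3-en-1-yl)oxiran-2-yl]methanol} | OC[C@@H]1O[C@@]1(C)CCC=C(C)C | intermediate
11 | (2R,3S)-1-chloro-2,3-epoxy-3,7-dimethyloct-6-ene | ClC[C@@H]1O[C@@]1(C)CCC=C(C)C | intermediate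
12 | lithium (3S)-1-chloro-3,7-dimethylocta-1,6-dien-3-olate (chlorovinyl geometry immaterial) | CC(C)=CCC[C@](C)(O[Li])C=CCl | intermediate
13 | (3S)-3,7-dimethyloct-6-en-1-yn-3-ol | CC(C)=CCC[C@](C)(O)C#C | intermediate
14 | triethyl{[(3S)-3,7-dimethyloct-6-en-1-yn-3-yl]oxy}silane | CC(C)=CCC[C@](C)(O[Si](CC)(CC)CC)C#C | intermediate
15 | 5-bromo-2-methylpent-2-ene | CC(C)=CCCBr | starting material
16 | (2E)-5-bromo-2-methylpent-2-en-1-ol | OC/C(C)=C/CCBr | intermediate
17 | (2E)-1,5-dibromo-2-methylpent-2-ene | BrC/C(C)=C/CCBr | intermediate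
18 | chlorobis(cyclopentadienyl)[(1E,3S)-3,7-dimethyl-3-(triethylsilyloxy)octa-1,6-dien-1-yl]zirconium | CC(C)=CCC[C@](C)(O[Si](CC)(CC)CC)/C=C/[Zr](Cl)(C1C=CC=C1)C1C=CC=C1 | intermediate
19 | (3E,6E,8S)-1-bromo-4,8,12-trimethyl-8-(triethylsilyloxy)trideca-3,6,11-triene | CC(C)=CCC[C@](C)(O[Si](CC)(CC)CC)/C=C/C/C(C)=C/CCBr | intermediate
20 | [(3E,6E,8S)-4,8,12-trimethyl-8-(triethylsilyloxy)trideca-3,6,11-trien-1-yl]magnesium bromide | CC(C)=CCC[C@](C)(O[Si](CC)(CC)CC)/C=C/C/C(C)=C/CC[Mg]Br | intermediate
21 | bromomagnesium (2S)-2,8-dimethyl-2-[(3E,6E,8S)-4,8,12-trimethyl-8-(triethylsilyloxy)trideca-3,6,11-trien-1-yl]-6-(triisopropylsilyloxy)-2H-chromen-4-olate | CC(C)=CCC[C@](C)(O[Si](CC)(CC)CC)/C=C/C/C(C)=C/CC[C@@]1(C)C=C(O[Mg]Br)c2cc(O[Si](C(C)C)(C(C)C)C(C)C)cc(C)c2O1 | intermediate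
22 | (2S)-2,8-dimethyl-2-[(3E,6E,8S)-4,8,12-trimethyl-8-(triethylsilyloxy)trideca-3,6,11-trien-1-yl]-6-(triisopropylsilyloxy)-2H-chromen-4-yl trifluoromethanesulfonate | CC(C)=CCC[C@](C)(O[Si](CC)(CC)CC)/C=C/C/C(C)=C/CC[C@@]1(C)C=C(OS(=O)(=O)C(F)(F)F)c2cc(O[Si](C(C)C)(C(C)C)C(C)C)cc(C)c2O1 | intermediate
23 | (2S)-2,8-dimethyl-2-[(3E,6E,8S)-4,8,12-trimethyl-8-(triethylsilyloxy)trideca-3,6,11-trien-1-yl]-6-(triisopropylsilyloxy)-2H-chromene | CC(C)=CCC[C@](C)(O[Si](CC)(CC)CC)/C=C/C/C(C)=C/CC[C@@]1(C)C=Cc2cc(O[Si](C(C)C)(C(C)C)C(C)C)cc(C)c2O1 | intermediate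
24 | (2S)-2-[(3E,6E,8S)-8-hydroxy-4,8,12-trimethyltrideca-3,6,11-trien-1-yl]-2,8-dimethyl-2H-chromen-6-ol | CC(C)=CCC[C@](C)(O)/C=C/C/C(C)=C/CC[C@@]1(C)C=Cc2cc(O)cc(C)c2O1 | target

**Count and risks**

Total step count: 13. Longest linear sequence: 8 steps (steps 4, 5, 6, 7, 10, 11, 12, 13).

The three steps most likely to fail:

Step 11 (proposed new method). The catalyst may not discriminate the two faces of the 2-methylchromone. The Grignard reagent may deprotonate the 2-methyl group or add to the carbonyl faster than the catalysed 1,4-path. The magnesium enolate may also resist O-triflation. The fallback uses known chemistry and sets out from 8 and 20. The ligand is omitted and the addition is run as the known chlorotrimethylsilane-accelerated stoichiometric organocopper conjugate addition, a reaction type established for β,β-disubstituted enones and for chromones (CuBr·SMe2 1 equiv, Me3SiCl 2 equiv, THF, −78 °C → −20 °C). This should give 2,8-dimethyl-2-[(3E,6E,8S)-4,8,12-trimethyl-8-(triethylsilyloxy)trideca-3,6,11-trien-1-yl]-6-(triisopropylsilyloxy)-4-(trimethylsilyloxy)-2H-chromene F1 as both C2 epimers. MeLi (THF, 0 °C) then regenerates the lithium enolate, and the same triflimide converts it into 22 together with its (2R)-epimer F2. Because C8' has a single configuration, the two are diastereomers, to be separated by preparative HPLC on a cellulose carbamate chiral stationary phase (at this stage, or after step 12 or 13 if resolution is better there). The route is rejoined at 22.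

Step 10. The π-allyl coupling may be slow or unselective: attack at the substituted allyl terminus (branched product), syn/anti isomerisation of the π-allyl palladium intermediate with loss of the E geometry, or reduction of the allylic bromide by residual zirconium hydride. The fallback sets out from 13 and 17 and changes both the bond-forming event and the way the E-alkene is set. Copper acetylide SN2 coupling (CuI 10 mol %, Cs2CO3, DMF, rt) should give (3E,8S)-1-bromo-4,8,12-trimethyltrideca-3,11-dien-6-yn-8-ol F3. Ruthenium-catalysed trans-hydrosilylation ([Cp*Ru(MeCN)3]PF6 cat., (EtO)3SiH, CH2Cl2, 0 °C → rt), which places silicon on the alkyne carbon distal to the hydroxyl group, should give (3E,6Z,8S)-1-bromo-4,8,12-trimethyl-6-(triethoxysilyl)trideca-3,6,11-trien-8-ol F4. Protodesilylation with retention (CuI, Bu4NF, THF, 0 °C → rt) should give (3E,6E,8S)-1-bromo-4,8,12-trimethyltrideca-3,6,11-trien-8-ol F5. Silylation as in step 7 (TESOTf, 2,6-lutidine) returns to 19.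

Step 12. A palladium hydride may walk along the skipped C3'/C6' diene, zerovalent palladium may ionise the allylic C2–O1 ether and erode C2, or the aryl silyl ether may be lost in warm formate/DMF. The fallback avoids palladium and sets out from enolate 21. Protic quench (aq. NH4Cl) in place of triflation should give (2S)-2,8-dimethyl-2-[(3E,6E,8S)-4,8,12-trimethyl-8-(triethylsilyloxy)trideca-3,6,11-trien-1-yl]-6-(triisopropylsilyloxy)-2,3-dihydro-4H-chromen-4-one F6. NaBH4 (MeOH/THF, 0 °C) should reduce it to the corresponding (2S,4RS)-3,4-dihydro-2H-chromen-4-ol F7, whose C4 configuration is immaterial. Syn-elimination of the benzylic alcohol with methyl N-(triethylammoniosulfonyl)carbamate (toluene, 50 °C) returns to 23.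

Further compounds
F1 | step 11 | (2RS)-2,8-dimethyl-2-[(3E,6E,8S)-4,8,12-trimethyl-8-(triethylsilyloxy)trideca-3,6,11-trien-1-yl]-6-(triisopropylsilyloxy)-4-(trimethylsilyloxy)-2H-chromene | CC(C)=CCC[C@](C)(O[Si](CC)(CC)CC)/C=C/C/C(C)=C/CCC1(C)C=C(O[Si](C)(C)C)c2cc(O[Si](C(C)C)(C(C)C)C(C)C)cc(C)c2O1
F2 | step 11 | (2R)-2,8-dimethyl-2-[(3E,6E,8S)-4,8,12-trimethyl-8-(triethylsilyloxy)trideca-3,6,11-trien-1-yl]-6-(triisopropylsilyloxy)-2H-chromen-4-yl trifluoromethanesulfonate | CC(C)=CCC[C@](C)(O[Si](CC)(CC)CC)/C=C/C/C(C)=C/CC[C@]1(C)C=C(OS(=O)(=O)C(F)(F)F)c2cc(O[Si](C(C)C)(C(C)C)C(C)C)cc(C)c2O1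
F3 | step 10 | (3E,8S)-1-bromo-4,8,12-trimethyltrideca-3,11-dien-6-yn-8-ol | CC(C)=CCC[C@](C)(O)C#CC/C(C)=C/CCBr
F4 | step 10 | (3E,6Z,8S)-1-bromo-4,8,12-trimethyl-6-(triethoxysilyl)trideca-3,6,11-trien-8-ol | CC(C)=CCC[C@](C)(O)/C=C(\[Si](OCC)(OCC)OCC)C/C(C)=C/CCBr
F5 | step 10 | (3E,6E,8S)-1-bromo-4,8,12-trimethyltrideca-3,6,11-trien-8-ol | CC(C)=CCC[C@](C)(O)/C=C/C/C(C)=C/CCBr
F6 | step 12 | (2S)-2,8-dimethyl-2-[(3E,6E,8S)-4,8,12-trimethyl-8-(triethylsilyloxy)trideca-3,6,11-trien-1-yl]-6-(triisopropylsilyloxy)-2,3-dihydro-4H-chromen-4-one | CC(C)=CCC[C@](C)(O[Si](CC)(CC)CC)/C=C/C/C(C)=C/CC[C@@]1(C)CC(=O)c2cc(O[Si](C(C)C)(C(C)C)C(C)C)cc(C)c2O1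
F7 | step 12 | (2S,4RS)-2,8-dimethyl-2-[(3E,6E,8S)-4,8,12-trimethyl-8-(triethylsilyloxy)trideca-3,6,11-trien-1-yl]-6-(triisopropylsilyloxy)-3,4-dihydro-2H-chromen-4-ol | CC(C)=CCC[C@](C)(O[Si](CC)(CC)CC)/C=C/C/C(C)=C/CC[C@@]1(C)CC(O)c2cc(O[Si](C(C)C)(C(C)C)C(C)C)cc(C)c2O1
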